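## The problem

Compound 25 is a 2,2-disubstituted 2H-chromene whose benzo ring (ring A) carries five different substituents: O1 at C8a, the vinylic C4 at C4a, hydroxyls at C5 and C8 (para to each other) and a 4-hydroxycinnamoyl group at C6. Only C7 bears hydrogen. The second aromatic ring (ring B) is attached through the enone of a 2'-hydroxychalcone.

The only stereocentre is C2, a fully substituted carbon bound to O1, a methyl group, C3 and the 4-hydroxy-4-methylpentyl chain. Nothing else in the molecule can induce it, so it has to come from the chiral pool and its C–O bond must never be broken. The real difficulty is therefore regiochemical: the acyl group must sit next to one particular hydroquinone oxygen on a ring with five different substituents.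

The fragile parts are the hydroquinone (air oxidation), the ortho-hydroxy enone (flavanone formation in hot acid or base), the styrene-like C3=C4 bond and the tertiary alcohol (ionisation in strong acid). Oxidation levels must therefore be set late and the last step must be mild.

The feature that opens the molecule is the sequence C8a(O1)–C8(O)–C7(H)–C6(C)–C5(O)–C4a. C8 with its oxygen and the C8a=C4a unit is an alkoxy(alkenyl)carbene built on a dihydropyran, C5 with its oxygen is carbon monoxide, and C6–C7 is a terminal alkyne with its substituent on C6.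

## Retrosynthesis

**25 from 24.** No skeletal bond is cut. The three phenols are masked as methoxymethyl ethers and the tertiary alcohol as a triethylsilyl ether in 24. Acetal protection is preferred to silyl or acyl protection on ring A because it survives DDQ and keeps the ring electron-rich. One dilute-acid solvolysis must release all four groups without closing the flavanone.

**24 from 22.** Two oxidation levels are retracted: C3=C4 to the chroman and the ketone to a silylated carbinol. Both are needed because the benzannulation delivers a saturated pyran ring and does not tolerate an ynone partner. The carbinol C–H of 22 is benzylic and cinnamylic and is the most hydridic position, so a dehydrogenation that spares it is not realistic. DDQ is instead asked to oxidise the silyl ether to enone 23 and then dehydrogenate the ring in the same flask.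

**22 from 20 and 19.** The bis-acetal 22 comes from quinone 20 by reduction to hydroquinone 21 and immediate alkylation. Quinone 20 comes from the 4-methoxyphenol 19. Passing through the quinone is the only way to remove the C8 methyl group without a strong Lewis acid. PhI(OAc)2 is chosen over (NH4)2Ce(NO3)6 because it engages only the free phenol and is not strongly acidic; the electron-rich styrene and the silyl ethers should be left alone.

**19 from 11 and 17.** This is the central cut: C8–C7, C6–C5 and C5–C4a, with C5 and its oxygen traced to a carbonyl ligand. Acylating a preformed 5,8-dioxygenated chroman would have to distinguish C6 from C7, which are electronically alike. Here the pattern follows from the mechanism. The precursors are a monocyclic chiral carbene complex 11 and a five-carbon enyne 17. The forward reaction must insert the terminal alkyne with its substituent next to the CO-derived carbon and leave the ionisable silyloxy carbon and the C2 stereocentre alone.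

**17 from 12 and 15.** The alkyne is a silylated ethynyl carbinol. Cutting the carbinol–alkyne bond gives enal 14 and ethynylmagnesium bromide 15. Enal 14 is the two-carbon Wittig homologue of aldehyde 13, the MOM ether of 4-hydroxybenzaldehyde 12. The carbinol is made racemic on purpose because it ends as the ketone.

**11 from 7 and 8.** The bond between the carbene carbon (C8) and the enol-ether carbon (C8a) is cut. The vinylic C–H next to oxygen in dihydropyran 7 is lithiated (9), added to Cr(CO)6 (8) to give acylchromate 10, and O-methylated. This is the standard way to such complexes and needs only a base-stable silyl group on the side-chain oxygen.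

**7 from 5.** The O1–C8a bond is cut. Dihydropyran 6, the alcohol of 7, is the endo cycloisomer of alkynediol 5. The ring oxygen is the original carbinol oxygen attacking an sp carbon, so the C2–O bond stays intact, unlike in any etherification at the tertiary centre.

**5 from 1.** The C4–C4a bond is cut between the tosylate carbon of 4 and acetylide. Tosylate 4 comes from triol 3 by selective primary sulfonylation. Triol 3 comes from (S)-linalool 1 by anti-Markovnikov hydroboration of the vinyl group (2) and radical Markovnikov hydration of the trisubstituted alkene. Hydroboration is placed first so the hydration meets a single alkene. A radical hydration is used because cationic or mercury-mediated hydration would let the 3-hydroxyl close a cyclic ether.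

## Roads not taken

**Alternative 1:** The cut is at both bonds to the ketone carbon. Forward, zerovalent palladium (from Pd(OAc)2 and a bulky phosphine) would insert into the C6–I bond of iodochromene A2, take up CO, and add the acylpalladium to 4-(methoxymethoxy)styrene A3. The product is the tris(methoxymethyl) ether A1.
- Merits: the enone is made at the right oxidation level and geometry, and A1 is one deprotection from 25. In late-stage convergence this road is better than the chosen one, which needs four steps after its key step.
- Weak points: A2 must already hold the chromene, the stereocentre, the hydroquinone pattern and an iodine placed at C6 rather than C7, so the regiochemical problem of ring A is only moved upstream. The acylpalladium must beat direct arylation of the styrene at an aryl iodide flanked by an acetal oxygen. The C3=C4 bond of A2 is itself a styrene that can compete.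
- Comparison: the chosen plan offers a ring A whose substitution follows from the mechanism, and a stereocentre that is never at risk.

**Alternative 2:** The cut is at O1–C8a. Forward, mild base would add the tertiary hydroxyl of the (Z)-alkenylquinone A5 to the quinone carbon, and enolisation would give the chromene hydroquinone ester A4.
- Merits: the step is redox-neutral and forms the pyran ring, the C3=C4 bond and the free hydroquinone at once. This is clearly better than the chosen plan, which spends three steps on quinone formation, reduction with protection, and dehydrogenation.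
- Weak points: A5 is a quinone bearing an ester, so it is a strong electrophile with a second, more activated site at C7. Its Z-alkene must be made and kept, since only the Z isomer can close. A4 still lacks the cinnamoyl group, so the ester must be turned into a methyl ketone and condensed with an aldehyde on an oxidation-prone hydroquinone that must be protected after all.
- Comparison: the chosen plan brings the complete C3 arm of the chalcone in with the alkyne and handles no acylquinone.

**Alternative 3:** The cut is at C3=C4. Forward, the second-generation Grubbs catalyst would join the two vinyl groups of diene A7 and give bromochromene A6 with loss of ethylene.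
- Merits: metathesis to 2H-chromenes is reliable, tolerates the free tertiary alcohol and makes the C3=C4 bond directly. In this respect it is as good as or better than the chosen plan, which needs a DDQ dehydrogenation.
- Weak points: A7 is an aryl ether of a tertiary allylic carbinol. Forming that C–O bond with retention is hard, since substitution at the tertiary centre is not available and cationic or allylmetal routes risk racemisation or attack at the primary terminus. The arene must be pentasubstituted with bromine correctly placed beforehand. A6 still needs metalation, addition to an enal and oxidation to reach the chalcone.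
- Comparison: the chosen plan never makes a bond to C2 and sets ring A's substitution in one step.

Key step: step 12

Remark on the chemistry: (S)-linalool 1 is taken to be available in high enantiomeric purity. Alkyne 17 is used as the racemate, so 18 to 22 are each expected as a pair of epimers at the silyloxy carbon, which converge when that carbon becomes the ketone in step 15.

## Steps

Step 1
Reactants: 1 (S)-linalool, (3S)-3,7-dimethylocta-1,6-dien-3-ol
Product: 2 (3S)-3,7-dimethyloct-6-ene-1,3-diol
Conditions: 9-BBN (2.5 equiv), THF, 0 → 23 °C; then NaOH (3 M aq.), H2O2 (30%), 0 → 23 °C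
Reagents that add atoms: hydrogen peroxide, OO
Why: 9-BBN hydroborates the monosubstituted vinyl group much faster than the trisubstituted alkene and places boron on the terminal carbon (anti-Markovnikov hydroboration–oxidation); the excess covers the hydroxyl proton and the carbinol stereocentre is not touched.

Step 2
Reactants: 2 (3S)-3,7-dimethyloct-6-ene-1,3-diol
Product: 3 (3S)-3,7-dimethyloctane-1,3,7-triol
Conditions: Co(acac)2 (0.2 equiv), PhSiH3 (2 equiv), O2 (1 atm), THF, 23 °C
Reagents that add atoms: dioxygen, O=O
Why: Mukaiyama hydration: hydrogen-atom transfer from a cobalt hydride gives the tertiary radical, which is trapped by O2 and reduced to the tertiary alcohol (Markovnikov). No cation is formed, so the 3-hydroxyl should not close a cyclic ether, and with the vinyl group gone there is only one alkene.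

Step 3
Reactants: 3 (3S)-3,7-dimethyloctane-1,3,7-triol
Product: 4 (3S)-3,7-dihydroxy-3,7-dimethyloctyl 4-methylbenzenesulfonate
Conditions: TsCl (1.1 equiv), Et3N, DMAP (0.05 equiv), CH2Cl2, 0 °C
Reagents that add atoms: 4-methylbenzenesulfonyl chloride, Cc1ccc(cc1)S(=O)(=O)Cl
Why: Selective sulfonylation: the primary hydroxyl reacts far faster than the two tertiary ones.

Step 4
Reactants: 4 (3S)-3,7-dihydroxy-3,7-dimethyloctyl 4-methylbenzenesulfonate
Product: 5 (6S)-2,6-dimethyldec-9-yne-2,6-diol
Conditions: LiC≡CH·H2NCH2CH2NH2 (4 equiv), DMSO, 15 → 23 °C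
Reagents that add atoms: lithium acetylide–ethylenediamine complex, [Li+].[C-]#C.NCCN
Why: SN2 displacement of a primary tosylate by acetylide in a dipolar aprotic solvent; the excess of reagent covers the two hydroxyl protons and a high acetylide concentration favours the intermolecular substitution.

Step 5
Reactants: 5 (6S)-2,6-dimethyldec-9-yne-2,6-diol
Product: 6 2-methyl-5-[(2S)-2-methyl-3,4-dihydro-2H-pyran-2-yl]pentan-2-ol
Conditions: W(CO)6 (0.25 equiv), Et3N, THF, hν (350 nm), 60 °C
Reagents that add atoms: none
Why: Alkynol endo-cycloisomerisation: photolysis frees a W(CO)5 fragment (zerovalent tungsten) that converts the terminal alkyne into a vinylidene, the hydroxyl four carbons away adds to the vinylidene carbon and protodemetalation gives the six-membered enol ether. The remote tertiary hydroxyl cannot reach the alkyne, and the stereocentre only supplies the oxygen.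

Step 6
Reactants: 6 2-methyl-5-[(2S)-2-methyl-3,4-dihydro-2H-pyran-2-yl]pentan-2-ol
Product: 7 triethyl({2-methyl-5-[(2S)-2-methyl-3,4-dihydro-2H-pyran-2-yl]pentan-2-yl}oxy)silane
Conditions: Et3SiOSO2CF3 (1.3 equiv), 2,6-lutidine (2.5 equiv), CH2Cl2, −78 °C
Reagents that add atoms: triethylsilyl trifluoromethanesulfonate, CC[Si](CC)(CC)OS(=O)(=O)C(F)(F)F
Why: A silyl triflate with a hindered base silylates tertiary alcohols; the base keeps the medium non-acidic, so the enol ether should survive.

Step 7
Reactants: 7 triethyl({2-methyl-5-[(2S)-2-methyl-3,4-dihydro-2H-pyran-2-yl]pentan-2-yl}oxy)silane; 8 chromium hexacarbonyl, Cr(CO)6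
Product: 11 pentacarbonyl{methoxy[(6S)-6-methyl-6-(4-methyl-4-triethylsilyloxypentyl)-5,6-dihydro-4H-pyran-2-yl]methylidene}chromium, via vinyllithium 9 (not isolated), via lithium acylchromate 10 (not isolated)
Conditions: t-BuLi (1.3 equiv), THF, −78 → 0 °C; 8 (1.2 equiv), Et2O, 0 → 23 °C; MeOSO2CF3 (1.5 equiv), CH2Cl2, 0 °C
Reagents that add atoms: methyl trifluoromethanesulfonate, COS(=O)(=O)C(F)(F)F
Why: Standard Fischer route to alkoxycarbene complexes: the vinylic hydrogen next to the ring oxygen is removed by t-BuLi, the vinyllithium adds to a carbonyl ligand of zerovalent chromium, and the acylchromate is O-methylated by the hard methylating agent. The tertiary silyl ether is inert to both the base and the methylating agent.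

Step 8
Reactants: 12 4-hydroxybenzaldehyde
Product: 13 4-(methoxymethoxy)benzaldehyde
Conditions: MOMCl (1.3 equiv), iPr2NEt, CH2Cl2, 0 → 23 °C
Reagents that add atoms: chloromethyl methyl ether, COCCl
Why: O-alkylation of the acidic phenol with a reactive α-chloro ether and an amine base.

Step 9
Reactants: 13 4-(methoxymethoxy)benzaldehyde
Product: 14 (2E)-3-[4-(methoxymethoxy)phenyl]prop-2-enal
Conditions: Ph3P=CHCHO (1.1 equiv), toluene, 80 °C
Reagents that add atoms: (triphenylphosphoranylidene)acetaldehyde, O=CC=P(c1ccccc1)(c1ccccc1)c1ccccc1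
Why: Wittig reaction of a stabilised ylide gives the E-enal; a near-stoichiometric amount of ylide limits a second homologation of the product.

Step 10
Reactants: 14 (2E)-3-[4-(methoxymethoxy)phenyl]prop-2-enal; 15 ethynylmagnesium bromide
Product: 16 (1E)-1-[4-(methoxymethoxy)phenyl]pent-1-en-4-yn-3-ol, racemic
Conditions: 15 (1.5 equiv, 0.5 M in THF), THF, −78 → 0 °C; aq. NH4Cl
Reagents that add atoms: none
Why: Grignard reagents add 1,2 to enals; no stereocontrol is wanted because this carbon ends as the ketone.

Step 11
Reactants: 16 (1E)-1-[4-(methoxymethoxy)phenyl]pent-1-en-4-yn-3-ol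
Product: 17 tert-butyl({(1E)-1-[4-(methoxymethoxy)phenyl]pent-1-en-4-yn-3-yl}oxy)dimethylsilane, racemic
Conditions: TBSCl (1.3 equiv), imidazole, DMF, 23 °C
Reagents that add atoms: tert-butyldimethylsilyl chloride, CC(C)(C)[Si](C)(C)Cl
Why: Standard silylation of a secondary alcohol under basic conditions, which avoid ionisation of the doubly allylic carbinol.

Step 12
Reactants: 11 pentacarbonyl{methoxy[(6S)-6-methyl-6-(4-methyl-4-triethylsilyloxypentyl)-5,6-dihydro-4H-pyran-2-yl]methylidene}chromium; 17 tert-butyl({(1E)-1-[4-(methoxymethoxy)phenyl]pent-1-en-4-yn-3-yl}oxy)dimethylsilane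
Product: 19 (2S)-6-{(2E)-1-[tert-butyl(dimethyl)silyloxy]-3-[4-(methoxymethoxy)phenyl]prop-2-en-1-yl}-8-methoxy-2-methyl-2-[4-methyl-4-(triethylsilyloxy)pentyl]-3,4-dihydro-2H-chromen-5-ol (two epimers at the silyloxy carbon), via arene tricarbonylchromium complex 18 (not isolated)
Conditions: 17 (1.8 equiv), THF (0.05 M, degassed), 50 °C; then air, Et2O, 23 °C, daylight; filtration through Et3N-deactivated silica
Reagents that add atoms: none
Why: Loss of one CO from 11 lets the alkyne coordinate and insert, giving a chromium vinylcarbene in which the former carbene carbon (C8) is bonded to the terminal alkyne carbon (C7); CO insertion then gives the chromium-bound dienylketene with the new C6–C5 bond. Ring A closes by 6π-electrocyclisation of this dienylketene onto the enol-ether carbon of the dihydropyran (C5–C4a, a six-membered carbocycle), and tautomerisation gives the phenol as the Cr(CO)3 complex 18, which air demetalates to 19. The closest known reaction type is the Dötz benzannulation of 2-dihydropyranyl(alkoxy)carbene chromium complexes with terminal alkynes to chroman-5-ols. No stereocentre is formed: C2 is remote and the silyloxy carbon is carried as the racemate. The regiochemistry needed (arm at C6 beside the CO-derived C5, hydrogen at C7 beside the methoxy carbon) is the normal steric outcome for a terminal alkyne. Phenol formation over cyclopentannulation is favoured by chromium, an alkenyl carbene and THF. The styryl double bond of 17 is not conjugated with the alkyne and should stay out. The moderate temperature and neutral work-up are meant to keep the silyloxy carbon beside the new phenol from ionising.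

Step 13
Reactants: 19 (2S)-6-{(2E)-1-[tert-butyl(dimethyl)silyloxy]-3-[4-(methoxymethoxy)phenyl]prop-2-en-1-yl}-8-methoxy-2-methyl-2-[4-methyl-4-(triethylsilyloxy)pentyl]-3,4-dihydro-2H-chromen-5-ol
Product: 20 (2S)-6-{(2E)-1-[tert-butyl(dimethyl)silyloxy]-3-[4-(methoxymethoxy)phenyl]prop-2-en-1-yl}-2-methyl-2-[4-methyl-4-(triethylsilyloxy)pentyl]-3,4-dihydro-2H-chromene-5,8-dione
Conditions: PhI(OAc)2 (1.1 equiv), MeCN/H2O (3:1), 0 °C
Reagents that add atoms: water, O
Why: Hypervalent-iodine oxidative demethylation of a 4-methoxyphenol: the free phenol exchanges onto trivalent iodine, loss of PhI gives a cation that water captures at the methoxy-bearing C8, and the hemiketal loses methanol to give the para-quinone. The reagent needs a free phenol, so ring B and the silyl ethers should not be addressed.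

Step 14
Reactants: 20 (2S)-6-{(2E)-1-[tert-butyl(dimethyl)silyloxy]-3-[4-(methoxymethoxy)phenyl]prop-2-en-1-yl}-2-methyl-2-[4-methyl-4-(triethylsilyloxy)pentyl]-3,4-dihydro-2H-chromene-5,8-dione
Product: 22 (2S)-6-{(2E)-1-[tert-butyl(dimethyl)silyloxy]-3-[4-(methoxymethoxy)phenyl]prop-2-en-1-yl}-5,8-bis(methoxymethoxy)-2-methyl-2-[4-methyl-4-(triethylsilyloxy)pentyl]-3,4-dihydro-2H-chromene, via hydroquinone 21 (not isolated)
Conditions: Na2S2O4 (aq.), THF/H2O, 23 °C, argon; then MOMCl (6 equiv), iPr2NEt (8 equiv), Bu4NI (0.1 equiv), CH2Cl2, 0 → 40 °C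
Reagents that add atoms: chloromethyl methyl ether, COCCl
Why: Dithionite reduces the quinone to the hydroquinone, which is alkylated at once to avoid air oxidation; iodide catalysis helps the hindered C5 oxygen, and the mildly basic medium avoids ionisation at the silyloxy carbon.

Step 15
Reactants: 22 (2S)-6-{(2E)-1-[tert-butyl(dimethyl)silyloxy]-3-[4-(methoxymethoxy)phenyl]prop-2-en-1-yl}-5,8-bis(methoxymethoxy)-2-methyl-2-[4-methyl-4-(triethylsilyloxy)pentyl]-3,4-dihydro-2H-chromene
Product: 24 (2E)-1-{(2S)-5,8-bis(methoxymethoxy)-2-methyl-2-[4-methyl-4-(triethylsilyloxy)pentyl]-2H-chromen-6-yl}-3-[4-(methoxymethoxy)phenyl]prop-2-en-1-one, via chroman enone 23 (not isolated)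
Conditions: DDQ (3.5 equiv), 1,4-dioxane, 23 °C, then 95 °C
Reagents that add atoms: none
Why: DDQ first abstracts hydride from the benzylic and cinnamylic C–H of the silyl ether, and the silyloxy cation collapses to enone 23 with loss of the silyl group (DDQ oxidation of allylic and benzylic silyl ethers). On heating, hydride abstraction at benzylic C4, assisted by O1 and the C5 oxygen, and loss of a C3 proton give the chromene (DDQ dehydrogenation of 2,2-dialkylchromans). The acetals, the tertiary silyl ether and the quaternary C2 offer no hydridic C–H.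

Step 16
Reactants: 24 (2E)-1-{(2S)-5,8-bis(methoxymethoxy)-2-methyl-2-[4-methyl-4-(triethylsilyloxy)pentyl]-2H-chromen-6-yl}-3-[4-(methoxymethoxy)phenyl]prop-2-en-1-one
Product: 25 (2E)-1-[(2S)-5,8-dihydroxy-2-(4-hydroxy-4-methylpentyl)-2-methyl-2H-chromen-6-yl]-3-(4-hydroxyphenyl)prop-2-en-1-one
Conditions: HCl (2 M in MeOH/H2O 9:1), 23 → 40 °C, argon
Reagents that add atoms: none
Why: Acid-catalysed acetal exchange of the three MOM ethers with methanol and solvolysis of the triethylsilyl ether, as used for MOM-protected 2'-hydroxychalcones. Dilute acid near room temperature and exclusion of air are chosen so that the tertiary alcohol, the chromene, the open chalcone form and the hydroquinone should persist.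

## Compound list

1 | (S)-linalool, (3S)-3,7-dimethylocta-1,6-dien-3-ol | CC(C)=CCC[C@](C)(O)C=C | starting material
2 | (3S)-3,7-dimethyloct-6-ene-1,3-diol | CC(C)=CCC[C@](C)(O)CCO | intermediate
3 | (3S)-3,7-dimethyloctane-1,3,7-triol | CC(C)(O)CCC[C@](C)(O)CCO | intermediate
4 | (3S)-3,7-dihydroxy-3,7-dimethyloctyl 4-methylbenzenesulfonate | CC(C)(O)CCC[C@](C)(O)CCOS(=O)(=O)c1ccc(C)cc1 | intermediate
5 | (6S)-2,6-dimethyldec-9-yne-2,6-diol | CC(C)(O)CCC[C@](C)(O)CCC#C | intermediate
6 | 2-methyl-5-[(2S)-2-methyl-3,4-dihydro-2H-pyran-2-yl]pentan-2-ol | CC(C)(O)CCC[C@@]1(C)CCC=CO1 | intermediate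
7 | triethyl({2-methyl-5-[(2S)-2-methyl-3,4-dihydro-2H-pyran-2-yl]pentan-2-yl}oxy)silane | CC(C)(O[Si](CC)(CC)CC)CCC[C@@]1(C)CCC=CO1 | intermediate
8 | chromium hexacarbonyl, Cr(CO)6 | O=C=[Cr](=C=O)(=C=O)(=C=O)(=C=O)=C=O | starting material
9 | [(6S)-6-methyl-6-(4-methyl-4-triethylsilyloxypentyl)-5,6-dihydro-4H-pyran-2-yl]lithium | CC(C)(O[Si](CC)(CC)CC)CCC[C@@]1(C)CCC=C([Li])O1 | intermediate (not isolated)
10 | lithium pentacarbonyl{[(6S)-6-methyl-6-(4-methyl-4-triethylsilyloxypentyl)-5,6-dihydro-4H-pyran-2-yl]carbonyl}chromate | [Li+].CC(C)(O[Si](CC)(CC)CC)CCC[C@@]1(C)CCC=C(O1)C([O-])=[Cr](=C=O)(=C=O)(=C=O)(=C=O)=C=O | intermediate (not isolated)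
11 | pentacarbonyl{methoxy[(6S)-6-methyl-6-(4-methyl-4-triethylsilyloxypentyl)-5,6-dihydro-4H-pyran-2-yl]methylidene}chromium | CC(C)(O[Si](CC)(CC)CC)CCC[C@@]1(C)CCC=C(O1)C(OC)=[Cr](=C=O)(=C=O)(=C=O)(=C=O)=C=O | intermediate
12 | 4-hydroxybenzaldehyde | O=Cc1ccc(O)cc1 | starting material
13 | 4-(methoxymethoxy)benzaldehyde | COCOc1ccc(C=O)cc1 | intermediate
14 | (2E)-3-[4-(methoxymethoxy)phenyl]prop-2-enal | COCOc1ccc(/C=C/C=O)cc1 | intermediate
15 | ethynylmagnesium bromide | C#C[Mg]Br | starting material
16 | (1E)-1-[4-(methoxymethoxy)phenyl]pent-1-en-4-yn-3-ol, racemic | C#CC(O)/C=C/c1ccc(OCOC)cc1 | intermediate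
17 | tert-butyl({(1E)-1-[4-(methoxymethoxy)phenyl]pent-1-en-4-yn-3-yl}oxy)dimethylsilane, racemic | C#CC(O[Si](C)(C)C(C)(C)C)/C=C/c1ccc(OCOC)cc1 | intermediate
18 | tricarbonylchromium complex of 19, chromium bound η6 to ring A (bonding written as a dot) | CC(C)(O[Si](CC)(CC)CC)CCC[C@@]1(C)CCc2c(O)c(C(O[Si](C)(C)C(C)(C)C)/C=C/c3ccc(OCOC)cc3)cc(OC)c2O1.O=C=[Cr](=C=O)=C=O | intermediate (not isolated)
19 | (2S)-6-{(2E)-1-[tert-butyl(dimethyl)silyloxy]-3-[4-(methoxymethoxy)phenyl]prop-2-en-1-yl}-8-methoxy-2-methyl-2-[4-methyl-4-(triethylsilyloxy)pentyl]-3,4-dihydro-2H-chromen-5-ol, two epimers at the silyloxy carbon | CC(C)(O[Si](CC)(CC)CC)CCC[C@@]1(C)CCc2c(O)c(C(O[Si](C)(C)C(C)(C)C)/C=C/c3ccc(OCOC)cc3)cc(OC)c2O1 | intermediate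
20 | (2S)-6-{(2E)-1-[tert-butyl(dimethyl)silyloxy]-3-[4-(methoxymethoxy)phenyl]prop-2-en-1-yl}-2-methyl-2-[4-methyl-4-(triethylsilyloxy)pentyl]-3,4-dihydro-2H-chromene-5,8-dione, two epimers at the silyloxy carbon | CC(C)(O[Si](CC)(CC)CC)CCC[C@@]1(C)CCC2=C(O1)C(=O)C=C(C(O[Si](C)(C)C(C)(C)C)/C=C/c3ccc(OCOC)cc3)C2=O | intermediate
21 | (2S)-6-{(2E)-1-[tert-butyl(dimethyl)silyloxy]-3-[4-(methoxymethoxy)phenyl]prop-2-en-1-yl}-2-methyl-2-[4-methyl-4-(triethylsilyloxy)pentyl]-3,4-dihydro-2H-chromene-5,8-diol, two epimers at the silyloxy carbon | CC(C)(O[Si](CC)(CC)CC)CCC[C@@]1(C)CCc2c(O)c(C(O[Si](C)(C)C(C)(C)C)/C=C/c3ccc(OCOC)cc3)cc(O)c2O1 | intermediate (not isolated)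
22 | (2S)-6-{(2E)-1-[tert-butyl(dimethyl)silyloxy]-3-[4-(methoxymethoxy)phenyl]prop-2-en-1-yl}-5,8-bis(methoxymethoxy)-2-methyl-2-[4-methyl-4-(triethylsilyloxy)pentyl]-3,4-dihydro-2H-chromene, two epimers at the silyloxy carbon | CC(C)(O[Si](CC)(CC)CC)CCC[C@@]1(C)CCc2c(OCOC)c(C(O[Si](C)(C)C(C)(C)C)/C=C/c3ccc(OCOC)cc3)cc(OCOC)c2O1 | intermediate
23 | (2E)-1-{(2S)-5,8-bis(methoxymethoxy)-2-methyl-2-[4-methyl-4-(triethylsilyloxy)pentyl]-3,4-dihydro-2H-chromen-6-yl}-3-[4-(methoxymethoxy)phenyl]prop-2-en-1-one | CC(C)(O[Si](CC)(CC)CC)CCC[C@@]1(C)CCc2c(OCOC)c(C(=O)/C=C/c3ccc(OCOC)cc3)cc(OCOC)c2O1 | intermediate (not isolated)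
24 | (2E)-1-{(2S)-5,8-bis(methoxymethoxy)-2-methyl-2-[4-methyl-4-(triethylsilyloxy)pentyl]-2H-chromen-6-yl}-3-[4-(methoxymethoxy)phenyl]prop-2-en-1-one | CC(C)(O[Si](CC)(CC)CC)CCC[C@@]1(C)C=Cc2c(OCOC)c(C(=O)/C=C/c3ccc(OCOC)cc3)cc(OCOC)c2O1 | intermediate
25 | (2E)-1-[(2S)-5,8-dihydroxy-2-(4-hydroxy-4-methylpentyl)-2-methyl-2H-chromen-6-yl]-3-(4-hydroxyphenyl)prop-2-en-1-one | CC(C)(O)CCC[C@@]1(C)C=Cc2c(O)c(C(=O)/C=C/c3ccc(O)cc3)cc(O)c2O1 | target

## Step count and risks

Total step count: 16. Longest linear sequence: 12 steps (steps 1 to 7 and 12 to 16, from 1). The alkyne branch (steps 8 to 11) has 4 steps.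

**Step 12 (key step).** The most likely failure is ionisation at the silyloxy carbon, which lies beside the newly formed, chromium-bound phenol and is stabilised by both aryl groups; this would lead to loss of the silanol and closure onto the phenol oxygen. A second risk is slow insertion of the α-branched alkyne, which would let the carbene complex decay thermally.

Fallback: keep the benzannulation but take the cinnamyl arm out of it. The fallback sets out from 11, which is heated under the conditions of step 12 with racemic tert-butyl(but-3-yn-2-yloxy)dimethylsilane, a stock reagent, to give the 6-(1-silyloxyethyl)chromanol F1. PhI(OAc)2 gives the quinone F2. Na2S2O4 gives the hydroquinone F3, which is capped with MOMCl to the bis(methoxymethyl) ether F4. DDQ oxidises the benzylic silyl ether to the acetylchroman F5 and, on heating, dehydrogenates it to the acetylchromene F6. Claisen–Schmidt condensation of F6 with aldehyde 13 (KOH, EtOH/H2O, 23 °C) forms the E-enone, and the route is rejoined at 24.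

**Step 15.** Once the arm has become an acyl group the ring is poorer in electrons, so hydride abstraction at C4 may stall; prolonged heating with excess DDQ may then erode the acetals or the silyl ether.

Fallback: separate the two oxidations and replace hydride abstraction at C4 by a radical path, which depends little on ring electronics. It sets out from 22: DDQ (1.2 equiv, CH2Cl2/pH 7 buffer, 0 °C) oxidises only the arm and 23 is isolated. N-Bromosuccinimide with a radical initiator in PhCF3 at 80 °C brominates the only benzylic CH2 to give the 4-bromochroman F7. DBU in toluene eliminates HBr across C3–C4 and the route is rejoined at 24.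

**Step 5.** Addition of a hindered tertiary hydroxyl to the tungsten vinylidene may be slow, so catalyst decay or exo-mode closure could compete with the endo closure.

Fallback: build the enol ether by hydroboration and dehydration instead of through a vinylidene. It sets out from 5: dicyclohexylborane (excess, THF, 0 °C) then NaBO3·4H2O turns the terminal alkyne into the aldehyde, which closes to the lactol F8. MsCl and Et3N (CH2Cl2, −20 → 40 °C) activate the anomeric hydroxyl and eliminate to the dihydropyran, and the route is rejoined at 6.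

**Step 4.** The 3-alkoxide generated by the basic reagent may displace the tosylate intramolecularly (four-membered ring closure, helped by the geminal substituents) faster than acetylide does.

Fallback: make that side reaction the route. It sets out from 4: KOtBu (THF, 0 → 23 °C) closes the oxetane F9. Lithium (trimethylsilyl)acetylide with BF3·OEt2 (THF, −78 °C) opens it at the unsubstituted carbon to the silylalkyne F10. K2CO3 in MeOH removes the C-silyl group and the route is rejoined at 5.

**Step 16.** Protic acid strong enough to cleave the unchelated aryl acetals may also promote closure of the 2'-hydroxychalcone to the flavanone, solvolysis of the tertiary alcohol or addition to the chromene.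

Fallback: give up the single protic solvolysis for a two-stage release in aprotic media. It sets out from 24: ZnBr2 and n-PrSH (CH2Cl2, 0 °C) transfer the three methoxymethyl groups to sulfur while the tertiary oxygen stays silylated, giving the triphenol silyl ether F11. Buffered fluoride (Bu4NF/AcOH, THF, 0 → 23 °C, argon) then removes the triethylsilyl group and the route ends at 25.

## Further compounds

F1 | step 12 | (2S)-6-{1-[tert-butyl(dimethyl)silyloxy]ethyl}-8-methoxy-2-methyl-2-[4-methyl-4-(triethylsilyloxy)pentyl]-3,4-dihydro-2H-chromen-5-ol | CC(C)(O[Si](CC)(CC)CC)CCC[C@@]1(C)CCc2c(O)c(C(C)O[Si](C)(C)C(C)(C)C)cc(OC)c2O1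
F2 | step 12 | (2S)-6-{1-[tert-butyl(dimethyl)silyloxy]ethyl}-2-methyl-2-[4-methyl-4-(triethylsilyloxy)pentyl]-3,4-dihydro-2H-chromene-5,8-dione | CC(C)(O[Si](CC)(CC)CC)CCC[C@@]1(C)CCC2=C(O1)C(=O)C=C(C(C)O[Si](C)(C)C(C)(C)C)C2=O
F3 | step 12 | (2S)-6-{1-[tert-butyl(dimethyl)silyloxy]ethyl}-2-methyl-2-[4-methyl-4-(triethylsilyloxy)pentyl]-3,4-dihydro-2H-chromene-5,8-diol | CC(C)(O[Si](CC)(CC)CC)CCC[C@@]1(C)CCc2c(O)c(C(C)O[Si](C)(C)C(C)(C)C)cc(O)c2O1
F4 | step 12 | (2S)-6-{1-[tert-butyl(dimethyl)silyloxy]ethyl}-5,8-bis(methoxymethoxy)-2-methyl-2-[4-methyl-4-(triethylsilyloxy)pentyl]-3,4-dihydro-2H-chromene | CC(C)(O[Si](CC)(CC)CC)CCC[C@@]1(C)CCc2c(OCOC)c(C(C)O[Si](C)(C)C(C)(C)C)cc(OCOC)c2O1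
F5 | step 12 | 1-{(2S)-5,8-bis(methoxymethoxy)-2-methyl-2-[4-methyl-4-(triethylsilyloxy)pentyl]-3,4-dihydro-2H-chromen-6-yl}ethan-1-one | CC(C)(O[Si](CC)(CC)CC)CCC[C@@]1(C)CCc2c(OCOC)c(C(C)=O)cc(OCOC)c2O1
F6 | step 12 | 1-{(2S)-5,8-bis(methoxymethoxy)-2-methyl-2-[4-methyl-4-(triethylsilyloxy)pentyl]-2H-chromen-6-yl}ethan-1-one | CC(C)(O[Si](CC)(CC)CC)CCC[C@@]1(C)C=Cc2c(OCOC)c(C(C)=O)cc(OCOC)c2O1
F7 | step 15 | (2E)-1-{(2S)-4-bromo-5,8-bis(methoxymethoxy)-2-methyl-2-[4-methyl-4-(triethylsilyloxy)pentyl]-3,4-dihydro-2H-chromen-6-yl}-3-[4-(methoxymethoxy)phenyl]prop-2-en-1-one, both C4 epimers | CC(C)(O[Si](CC)(CC)CC)CCC[C@@]1(C)CC(Br)c2c(OCOC)c(C(=O)/C=C/c3ccc(OCOC)cc3)cc(OCOC)c2O1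
F8 | step 5 | (6S)-6-(4-hydroxy-4-methylpentyl)-6-methyloxan-2-ol, both anomers | CC(C)(O)CCC[C@@]1(C)CCCC(O)O1
F9 | step 4 | 2-methyl-5-[(2S)-2-methyloxetan-2-yl]pentan-2-ol | CC(C)(O)CCC[C@@]1(C)CCO1
F10 | step 4 | (6S)-2,6-dimethyl-10-(trimethylsilyl)dec-9-yne-2,6-diol | CC(C)(O)CCC[C@](C)(O)CCC#C[Si](C)(C)C
F11 | step 16 | (2E)-1-{(2S)-5,8-dihydroxy-2-methyl-2-[4-methyl-4-(triethylsilyloxy)pentyl]-2H-chromen-6-yl}-3-(4-hydroxyphenyl)prop-2-en-1-one | CC(C)(O[Si](CC)(CC)CC)CCC[C@@]1(C)C=Cc2c(O)c(C(=O)/C=C/c3ccc(O)cc3)cc(O)c2O1
A1 | alternative 1 | (2E)-1-[(2S)-2-(4-hydroxy-4-methylpentyl)-5,8-bis(methoxymethoxy)-2-methyl-2H-chromen-6-yl]-3-[4-(methoxymethoxy)phenyl]prop-2-en-1-one | CC(C)(O)CCC[C@@]1(C)C=Cc2c(OCOC)c(C(=O)/C=C/c3ccc(OCOC)cc3)cc(OCOC)c2O1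
A2 | alternative 1 | 5-[(2S)-6-iodo-5,8-bis(methoxymethoxy)-2-methyl-2H-chromen-2-yl]-2-methylpentan-2-ol | CC(C)(O)CCC[C@@]1(C)C=Cc2c(OCOC)c(I)cc(OCOC)c2O1
A3 | alternative 1 | 1-ethenyl-4-(methoxymethoxy)benzene | C=Cc1ccc(OCOC)cc1
A4 | alternative 2 | methyl (2S)-5,8-dihydroxy-2-(4-hydroxy-4-methylpentyl)-2-methyl-2H-chromene-6-carboxylate | CC(C)(O)CCC[C@@]1(C)C=Cc2c(O)c(C(=O)OC)cc(O)c2O1
A5 | alternative 2 | methyl 5-[(1Z,3S)-3,7-dihydroxy-3,7-dimethyloct-1-en-1-yl]-3,6-dioxocyclohexa-1,4-diene-1-carboxylate | CC(C)(O)CCC[C@](C)(O)/C=C\C1=CC(=O)C=C(C(=O)OC)C1=O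
A6 | alternative 3 | 5-[(2S)-6-bromo-5,8-bis(methoxymethoxy)-2-methyl-2H-chromen-2-yl]-2-methylpentan-2-ol | CC(C)(O)CCC[C@@]1(C)C=Cc2c(OCOC)c(Br)cc(OCOC)c2O1
A7 | alternative 3 | (6S)-6-[4-bromo-2-ethenyl-3,6-bis(methoxymethoxy)phenoxy]-2,6-dimethyloct-7-en-2-ol | CC(C)(O)CCC[C@@](C)(C=C)Oc1c(OCOC)cc(Br)c(OCOC)c1C=C
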